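**Plan**

- Retrosynthesis: (a) the C3–C1' bond between ring C and ring B (Suzuki coupling of iodochromone 19 with chromenyl boronate 8); (b) the C3–C2 bond of the dimethylpyran ring D, leading back to an ortho-ethynylaryl isopropyl ether; (c) ring C at O1–C2 and C2–C3 (enaminone, iodocyclisation); (d) the ring A side chain at C6–CH2 and the ring A oxygen O1 at its C–O bond.
- Enabling feature: C2 of ring D is a tertiary carbon bound to the ring oxygen and two methyl groups, i.e. the methine carbon of an aryl isopropyl ether after loss of hydride; C3=C4 is an arylalkyne after gain of hydride. The isopropyl C–H lies 1,5 to the alkyne carbon on C3' of ring B, so ring D is a redox isomer of alkyne 6 and can close by internal hydride transfer followed by C3–C2 bond formation.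
- Forward order: ring B is dressed (isopropyl ether, ortho-formyl, silyl ether, alkyne), ring D is closed, and the bromide is borylated. In parallel the side chain is placed between the two protected oxygens of a resorcinol, the third oxygen is introduced para to it by C–H borylation/oxidation (a symmetric phenol, so only the 6-alkyl chromone can form), and ring C is built. The halves are coupled and all protecting groups leave in one operation.
- Stereochemistry: the target has no stereocentre; the cis C3=C4 alkene of ring D is fixed by the ring.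

Key step: step 5

Assumption: 1,3-bis(methoxymethoxy)benzene 9 is taken as a catalogue compound; it is otherwise one step from resorcinol (MOMCl, i-Pr2NEt).

**Route**

Step 1
Reactants: 1 4-bromobenzene-1,3-diol (4-bromoresorcinol); 2 2-bromopropane
Product: 3 2-bromo-5-(propan-2-yloxy)phenol
Conditions: K2CO3 (1.1 equiv), DMF, 60 °C
Reagents that add atoms: none
Why: Williamson ether synthesis; the hydroxyl para to bromine is the less hindered one and its phenoxide the better nucleophile, so mono-alkylation should occur mainly there, with the isomer and the bis-ether removed by chromatography.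

Step 2
Reactants: 3 2-bromo-5-(propan-2-yloxy)phenol
Product: 4 3-bromo-2-hydroxy-6-(propan-2-yloxy)benzaldehyde
Conditions: MgCl2, Et3N, (CH2O)n, MeCN, reflux; aq. HCl work-up
Reagents that add atoms: formaldehyde (as paraformaldehyde), C=O
Why: Magnesium-mediated ortho-formylation of a phenol (Casnati–Skattebøl) delivers formaldehyde only ortho to the phenoxide, and the single free ortho position lies between the two oxygens, so the future C4 of ring D is placed without ambiguity.

Step 3
Reactants: 4 3-bromo-2-hydroxy-6-(propan-2-yloxy)benzaldehyde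
Product: 5 3-bromo-6-(propan-2-yloxy)-2-[(triisopropylsilyl)oxy]benzaldehyde
Conditions: TIPSOTf, 2,6-lutidine, CH2Cl2, 0 °C to rt
Reagents that add atoms: triisopropylsilyl trifluoromethanesulfonate, CC(C)[Si](OS(=O)(=O)C(F)(F)F)(C(C)C)C(C)C
Why: O-silylation with a silyl triflate should overcome the hindered, hydrogen-bonded phenol; the TIPS ether has no O–C–H to donate in step 5 and shields its oxygen.

Step 4
Reactants: 5 3-bromo-6-(propan-2-yloxy)-2-[(triisopropylsilyl)oxy]benzaldehyde
Product: 6 1-bromo-3-ethynyl-4-(propan-2-yloxy)-2-[(triisopropylsilyl)oxy]benzene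
Conditions: Me3SiCHN2, LiN(i-Pr)2, THF, −78 °C to rt; H2O
Reagents that add atoms: (trimethylsilyl)diazomethane, C[Si](C)(C)C=[N+]=[N-]
Why: Colvin rearrangement (addition of lithiated trimethylsilyldiazomethane, Peterson elimination, 1,2-hydrogen shift of the alkylidene carbene) gives the terminal alkyne without the alkyllithium of a Corey–Fuchs sequence, which would attack the aryl bromide.

Step 5
Reactants: 6 1-bromo-3-ethynyl-4-(propan-2-yloxy)-2-[(triisopropylsilyl)oxy]benzene
Product: 7 6-bromo-2,2-dimethyl-5-[(triisopropylsilyl)oxy]-2H-chromene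
Conditions: [(XPhos)Au(NCMe)]SbF6 (5 mol %), MeNO2 (0.05 M), 4 Å sieves, 100 °C
Reagents that add atoms: none
Why: Proposed new method: cationic monovalent gold binds the terminal alkyne and, because the 2,6-dioxygenated aryl group stabilises positive charge at the internal alkyne carbon, slips to the terminal carbon, so that the isopropyl methine C–H, held 1,5 to the internal carbon by the aryl ether, can deliver hydride through space (1,5-hydride shift) to give a (Z)-alkenylgold and a tertiary aryloxy-stabilised oxocarbenium ion. After rotation about the aryl–alkenyl bond the gold-bearing carbon attacks the oxocarbenium carbon with retention, forming the C3–C2 bond of ring D and releasing the catalyst, so the net change is a redox-neutral cycloisomerisation that consumes no reagent. The closest known reaction types are the gold- and PtI4-catalysed 1,5-hydride shift/cyclisation (hydroalkylation) of alkynyl ethers and the Lewis acid-catalysed hydride-transfer cyclisation of ortho-vinylaryl alkyl ethers to chromans; an aryl isopropyl ether donor paired with an unactivated ortho-ethynyl acceptor has not been shown. The six-membered ring closes in a 6-endo-trig mode at the C=O+ unit (both of its atoms end in the ring), and no stereocentre is formed, the ring alkene being cis of necessity. The step needs chemoselectivity for C–H hydride transfer over attack of an ether oxygen on the alkyne (benzofuran formation): oxygen attack would have to occur at the terminal, electronically disfavoured carbon and is reversible because a secondary alkyl group does not migrate, the silyl ether oxygen is shielded and has no O–C–H, and once C4 has taken the hydride only C3 carries gold, so no other ring can form.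

Step 6
Reactants: 7 6-bromo-2,2-dimethyl-5-[(triisopropylsilyl)oxy]-2H-chromene
Product: 8 2,2-dimethyl-6-(4,4,5,5-tetramethyl-1,3,2-dioxaborolan-2-yl)-5-[(triisopropylsilyl)oxy]-2H-chromene
Conditions: B2pin2, PdCl2(dppf) (5 mol %), KOAc, 1,4-dioxane, 90 °C
Reagents that add atoms: bis(pinacolato)diboron, CC1(C)OB(OC1(C)C)B1OC(C)(C)C(C)(C)O1
Why: Miyaura borylation of the aryl bromide; the weak acetate base should leave the chromene alkene and the silyl ether untouched.

Step 7
Reactants: 9 1,3-bis(methoxymethoxy)benzene; 10 1-bromo-3-methylbut-2-ene (prenyl bromide)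
Product: 12 1,3-bis(methoxymethoxy)-2-(3-methylbut-2-en-1-yl)benzene, via aryllithium 11 (not isolated)
Conditions: n-BuLi, THF, 0 °C; then 10, −78 °C to rt
Reagents that add atoms: none
Why: Directed ortho-metalation at the position between the two MOM ethers followed by SN2 alkylation with the allylic bromide places the C5 chain between the future O5 and O7.

Step 8
Reactants: 12 1,3-bis(methoxymethoxy)-2-(3-methylbut-2-en-1-yl)benzene
Product: 13 4-[2,6-bis(methoxymethoxy)phenyl]-2-methylbutan-2-ol
Conditions: Co(acac)2 (20 mol %), PhSiH3, O2 (1 atm), THF, rt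
Reagents that add atoms: dioxygen, O=O
Why: Mukaiyama hydration (hydrogen-atom transfer from a cobalt hydride, trapping of the tertiary radical by oxygen) gives the Markovnikov tertiary alcohol under neutral conditions that spare the MOM ethers.

Step 9
Reactants: 13 4-[2,6-bis(methoxymethoxy)phenyl]-2-methylbutan-2-ol
Product: 15 4-(3-hydroxy-3-methylbutyl)-3,5-bis(methoxymethoxy)phenol, via arylboronate 14 (not isolated)
Conditions: B2pin2, [Ir(OMe)(cod)]2 (1.5 mol %), 4,4'-di-tert-butyl-2,2'-bipyridine (3 mol %), THF, 80 °C; then H2O2, NaOH, THF/H2O, 0 °C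
Reagents that add atoms: hydrogen peroxide, OO
Why: Iridium-catalysed C–H borylation is sterically governed and should take the only ring C–H without an ortho substituent (para to the side chain); oxidation of the C–B bond then gives a symmetric phenol, so the later chromone closure can only give the 6-alkyl-5,7-dioxygenated pattern.

Step 10
Reactants: 15 4-(3-hydroxy-3-methylbutyl)-3,5-bis(methoxymethoxy)phenol
Product: 17 1-[2-hydroxy-5-(3-hydroxy-3-methylbutyl)-4,6-bis(methoxymethoxy)phenyl]ethan-1-one, via trilithio species 16 (not isolated)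
Conditions: n-BuLi (3.3 equiv), TMEDA, THF, −78 to 0 °C; then MeC(O)N(OMe)Me, −78 °C to rt; aq. NH4Cl
Reagents that add atoms: N-methoxy-N-methylacetamide, CC(=O)N(C)OC
Why: Directed ortho-metalation of the lithium phenoxide (the two remaining ring hydrogens are equivalent and each lies between OLi and OMOM) followed by acylation with a Weinreb amide, whose chelated tetrahedral adduct should stop the reaction at the methyl ketone.

Step 11
Reactants: 17 1-[2-hydroxy-5-(3-hydroxy-3-methylbutyl)-4,6-bis(methoxymethoxy)phenyl]ethan-1-one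
Product: 19 6-(3-hydroxy-3-methylbutyl)-3-iodo-5,7-bis(methoxymethoxy)-4H-chromen-4-one, via enaminone 18 (not isolated)
Conditions: Me2NCH(OMe)2, 90 °C; concentrate; then I2, pyridine, CHCl3, rt
Reagents that add atoms: N,N-dimethylformamide dimethyl acetal, COC(OC)N(C)C; iodine, II
Why: Enaminone formation with the amide acetal followed by iodine-induced cyclisation (α-iodination, conjugate attack of the only free phenol, loss of dimethylamine) is the standard route to 3-iodochromones, and the pyridine buffer should protect the MOM ethers and the tertiary alcohol.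

Step 12
Reactants: 8 2,2-dimethyl-6-(4,4,5,5-tetramethyl-1,3,2-dioxaborolan-2-yl)-5-[(triisopropylsilyl)oxy]-2H-chromene; 19 6-(3-hydroxy-3-methylbutyl)-3-iodo-5,7-bis(methoxymethoxy)-4H-chromen-4-one
Product: 20 3-{2,2-dimethyl-5-[(triisopropylsilyl)oxy]-2H-chromen-6-yl}-6-(3-hydroxy-3-methylbutyl)-5,7-bis(methoxymethoxy)-4H-chromen-4-one
Conditions: Pd(OAc)2 (5 mol %), SPhos (10 mol %), K3PO4, 1,4-dioxane/H2O, 60 °C
Reagents that add atoms: none
Why: Suzuki–Miyaura coupling; the α-iodoenone of 19 undergoes oxidative addition readily, the SPhos-ligated palladium catalyst is suited to ortho-substituted boronates, and the chromene alkene, MOM ethers, silyl ether and tertiary alcohol are inert.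

Step 13
Reactants: 20 3-{2,2-dimethyl-5-[(triisopropylsilyl)oxy]-2H-chromen-6-yl}-6-(3-hydroxy-3-methylbutyl)-5,7-bis(methoxymethoxy)-4H-chromen-4-one
Product: 22 Kanzonol T [5,7-dihydroxy-3-(5-hydroxy-2,2-dimethyl-2H-chromen-6-yl)-6-(3-hydroxy-3-methylbutyl)-4H-chromen-4-one], via silyl ether 21 (not isolated)
Conditions: TMSOTf, 2,2'-bipyridyl, MeCN, 0 °C to rt; then TBAF, THF, 0 °C; aq. NH4Cl
Reagents that add atoms: none
Why: Acetal exchange followed by fluoride desilylation: TMSOTf/2,2'-bipyridyl converts the aryl MOM ethers into trimethylsilyl ethers without free acid (so the tertiary alcohol, silylated in passing, cannot ionise and close onto a neighbouring phenol, and the chromene is spared), and fluoride then cleaves all four silyl ethers.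

**Compound list**

1 | 4-bromobenzene-1,3-diol (4-bromoresorcinol) | Oc1ccc(Br)c(O)c1 | starting material
2 | 2-bromopropane | CC(C)Br | starting material
3 | 2-bromo-5-(propan-2-yloxy)phenol | CC(C)Oc1ccc(Br)c(O)c1 | intermediate
4 | 3-bromo-2-hydroxy-6-(propan-2-yloxy)benzaldehyde | CC(C)Oc1ccc(Br)c(O)c1C=O | intermediate
5 | 3-bromo-6-(propan-2-yloxy)-2-[(triisopropylsilyl)oxy]benzaldehyde | CC(C)Oc1ccc(Br)c(O[Si](C(C)C)(C(C)C)C(C)C)c1C=O | intermediate
6 | 1-bromo-3-ethynyl-4-(propan-2-yloxy)-2-[(triisopropylsilyl)oxy]benzene | CC(C)Oc1ccc(Br)c(O[Si](C(C)C)(C(C)C)C(C)C)c1C#C | intermediate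
7 | 6-bromo-2,2-dimethyl-5-[(triisopropylsilyl)oxy]-2H-chromene | CC1(C)C=Cc2c(O1)ccc(Br)c2O[Si](C(C)C)(C(C)C)C(C)C | intermediate
8 | 2,2-dimethyl-6-(4,4,5,5-tetramethyl-1,3,2-dioxaborolan-2-yl)-5-[(triisopropylsilyl)oxy]-2H-chromene | CC1(C)C=Cc2c(O1)ccc(B3OC(C)(C)C(C)(C)O3)c2O[Si](C(C)C)(C(C)C)C(C)C | intermediate
9 | 1,3-bis(methoxymethoxy)benzene | COCOc1cccc(OCOC)c1 | starting material
10 | 1-bromo-3-methylbut-2-ene (prenyl bromide) | CC(C)=CCBr | starting material
11 | [2,6-bis(methoxymethoxy)phenyl]lithium (not isolated) | [Li]c1c(OCOC)cccc1OCOC | intermediate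
12 | 1,3-bis(methoxymethoxy)-2-(3-methylbut-2-en-1-yl)benzene | COCOc1cccc(OCOC)c1CC=C(C)C | intermediate
13 | 4-[2,6-bis(methoxymethoxy)phenyl]-2-methylbutan-2-ol | COCOc1cccc(OCOC)c1CCC(C)(C)O | intermediate
14 | 4-[2,6-bis(methoxymethoxy)-4-(4,4,5,5-tetramethyl-1,3,2-dioxaborolan-2-yl)phenyl]-2-methylbutan-2-ol (not isolated) | COCOc1cc(B2OC(C)(C)C(C)(C)O2)cc(OCOC)c1CCC(C)(C)O | intermediate
15 | 4-(3-hydroxy-3-methylbutyl)-3,5-bis(methoxymethoxy)phenol | COCOc1cc(O)cc(OCOC)c1CCC(C)(C)O | intermediate
16 | trilithio derivative of 15: lithium phenoxide, lithium tertiary alkoxide and aryllithium at C2 (not isolated) | [Li]Oc1cc(OCOC)c(CCC(C)(C)O[Li])c(OCOC)c1[Li] | intermediate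
17 | 1-[2-hydroxy-5-(3-hydroxy-3-methylbutyl)-4,6-bis(methoxymethoxy)phenyl]ethan-1-one | CC(=O)c1c(O)cc(OCOC)c(CCC(C)(C)O)c1OCOC | intermediate
18 | (E)-3-(dimethylamino)-1-[2-hydroxy-5-(3-hydroxy-3-methylbutyl)-4,6-bis(methoxymethoxy)phenyl]prop-2-en-1-one (not isolated) | CN(C)/C=C/C(=O)c1c(O)cc(OCOC)c(CCC(C)(C)O)c1OCOC | intermediate
19 | 6-(3-hydroxy-3-methylbutyl)-3-iodo-5,7-bis(methoxymethoxy)-4H-chromen-4-one | CC(C)(O)CCc1c(OCOC)cc2occ(I)c(=O)c2c1OCOC | intermediate
20 | 3-{2,2-dimethyl-5-[(triisopropylsilyl)oxy]-2H-chromen-6-yl}-6-(3-hydroxy-3-methylbutyl)-5,7-bis(methoxymethoxy)-4H-chromen-4-one | CC(C)(O)CCc1c(OCOC)cc2occ(-c3ccc4c(c3O[Si](C(C)C)(C(C)C)C(C)C)C=CC(C)(C)O4)c(=O)c2c1OCOC | intermediate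
21 | 3-{2,2-dimethyl-5-[(triisopropylsilyl)oxy]-2H-chromen-6-yl}-6-{3-methyl-3-[(trimethylsilyl)oxy]butyl}-5,7-bis[(trimethylsilyl)oxy]-4H-chromen-4-one (not isolated) | C[Si](C)(C)OC(C)(C)CCc1c(O[Si](C)(C)C)cc2occ(-c3ccc4c(c3O[Si](C(C)C)(C(C)C)C(C)C)C=CC(C)(C)O4)c(=O)c2c1O[Si](C)(C)C | intermediate
22 | Kanzonol T, 5,7-dihydroxy-3-(5-hydroxy-2,2-dimethyl-2H-chromen-6-yl)-6-(3-hydroxy-3-methylbutyl)-4H-chromen-4-one | CC(C)(O)CCc1c(O)cc2occ(-c3ccc4c(c3O)C=CC(C)(C)O4)c(=O)c2c1O | target

**Step count and risks**

Total steps: 13. Longest linear sequence: 8 steps (steps 1 to 6, then 12 and 13, from 1); the other branch runs 7 steps from 9.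

Steps most likely to fail:

1. Step 5 (proposed new method). The aryl ether C–H may be too weakly hydridic for transfer to the gold-bound alkyne. Alternatively the isopropoxy oxygen may add to the alkyne and lose its alkyl group (benzofuran formation), or adventitious water may hydrate the alkyne.
Fallback, from 1 back to 7, by ring-closing metathesis at C3=C4. Compound 1 is O-alkylated at the hydroxyl para to bromine with 3-chloro-3-methylbut-1-yne (CuCl2 cat., DBU, MeCN, 0 °C) to give 2-bromo-5-[(2-methylbut-3-yn-2-yl)oxy]phenol F1. Ortho-formylation (MgCl2, Et3N, paraformaldehyde) gives 3-bromo-2-hydroxy-6-[(2-methylbut-3-yn-2-yl)oxy]benzaldehyde F2, and silylation (TIPSOTf, 2,6-lutidine) gives 3-bromo-6-[(2-methylbut-3-yn-2-yl)oxy]-2-[(triisopropylsilyl)oxy]benzaldehyde F3. Semihydrogenation (H2, Pd/CaCO3 poisoned with Pb(OAc)2, quinoline) gives 3-bromo-6-[(2-methylbut-3-en-2-yl)oxy]-2-[(triisopropylsilyl)oxy]benzaldehyde F4. Wittig methylenation (Ph3P=CH2, THF, 0 °C) gives 1-bromo-3-ethenyl-4-[(2-methylbut-3-en-2-yl)oxy]-2-[(triisopropylsilyl)oxy]benzene F5. Metathesis with the second-generation Grubbs catalyst RuCl2(H2IMes)(PCy3)(=CHPh) (CH2Cl2, 40 °C) should then give 7.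

2. Step 10. Metalation of the polyanion may be incomplete or misdirected (lateral lithiation at the benzylic CH2, aggregation), or the phenoxide may be O-acylated.
Fallback, from 15 back to 17, by electrophilic formylation instead of metalation. Compound 15 is formylated ortho to its hydroxyl (MgCl2, Et3N, paraformaldehyde, MeCN, reflux) to give 2-hydroxy-5-(3-hydroxy-3-methylbutyl)-4,6-bis(methoxymethoxy)benzaldehyde F6. Excess MeMgBr (THF, 0 °C) gives racemic 4-[4-hydroxy-3-(1-hydroxyethyl)-2,6-bis(methoxymethoxy)phenyl]-2-methylbutan-2-ol F7, and MnO2 (CH2Cl2, rt) should oxidise the benzylic alcohol to 17.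

3. Step 12. The hindered ortho-silyloxy boronate may undergo protodeboronation, transmetalation may be slow, and the silyl ether may be lost under aqueous base.
Fallback, from 7 and 19 back to 20, by Negishi coupling. Bromide 7 undergoes bromine–lithium exchange (n-BuLi, THF, −78 °C) to {2,2-dimethyl-5-[(triisopropylsilyl)oxy]-2H-chromen-6-yl}lithium F8, which is transmetalated at once with ZnCl2 to chloro{2,2-dimethyl-5-[(triisopropylsilyl)oxy]-2H-chromen-6-yl}zinc F9. This is used in excess (the free tertiary alcohol of 19 consumes some) and coupled with 19 (Pd(OAc)2, SPhos, THF, 50 °C) to give 20 without base or water.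

**Further compounds**

F1 | step 5 | 2-bromo-5-[(2-methylbut-3-yn-2-yl)oxy]phenol | C#CC(C)(C)Oc1ccc(Br)c(O)c1
F2 | step 5 | 3-bromo-2-hydroxy-6-[(2-methylbut-3-yn-2-yl)oxy]benzaldehyde | C#CC(C)(C)Oc1ccc(Br)c(O)c1C=O
F3 | step 5 | 3-bromo-6-[(2-methylbut-3-yn-2-yl)oxy]-2-[(triisopropylsilyl)oxy]benzaldehyde | C#CC(C)(C)Oc1ccc(Br)c(O[Si](C(C)C)(C(C)C)C(C)C)c1C=O
F4 | step 5 | 3-bromo-6-[(2-methylbut-3-en-2-yl)oxy]-2-[(triisopropylsilyl)oxy]benzaldehyde | C=CC(C)(C)Oc1ccc(Br)c(O[Si](C(C)C)(C(C)C)C(C)C)c1C=O
F5 | step 5 | 1-bromo-3-ethenyl-4-[(2-methylbut-3-en-2-yl)oxy]-2-[(triisopropylsilyl)oxy]benzene | C=CC(C)(C)Oc1ccc(Br)c(O[Si](C(C)C)(C(C)C)C(C)C)c1C=C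
F6 | step 10 | 2-hydroxy-5-(3-hydroxy-3-methylbutyl)-4,6-bis(methoxymethoxy)benzaldehyde | O=Cc1c(O)cc(OCOC)c(CCC(C)(C)O)c1OCOC
F7 | step 10 | racemic 4-[4-hydroxy-3-(1-hydroxyethyl)-2,6-bis(methoxymethoxy)phenyl]-2-methylbutan-2-ol | CC(O)c1c(O)cc(OCOC)c(CCC(C)(C)O)c1OCOC
F8 | step 12 | {2,2-dimethyl-5-[(triisopropylsilyl)oxy]-2H-chromen-6-yl}lithium | [Li]c1ccc2OC(C)(C)C=Cc2c1O[Si](C(C)C)(C(C)C)C(C)C
F9 | step 12 | chloro{2,2-dimethyl-5-[(triisopropylsilyl)oxy]-2H-chromen-6-yl}zinc | Cl[Zn]c1ccc2OC(C)(C)C=Cc2c1O[Si](C(C)C)(C(C)C)C(C)C
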